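**Plan**

1. Retrosynthetic cuts, in order: the three O–Si bonds (global desilylation); C2–H2 back to a γ-lactone C2=O (a temporary oxidation level); the exocyclic C3–CH(OH)Ar bond (lactone-enolate aldol, then oxidation and chelate-controlled reduction); the ring bond O1–C5 by retro-Baeyer–Villiger; the cyclobutanone by retro-[2+2] to an allylarene and dichloroketene.
2. Enabling feature: in the oxolane (O1, C2, C3 carrying the carbinol, C4 carrying the benzyl group, C5), C4 is flanked by the ring carbons C5 and C3. With C2 as a carbonyl, these are the two enantiotopic α-CH2 groups of a σ-symmetric 3-(arylmethyl)cyclobutanone. Oxygen insertion between C2 and C5 therefore makes the O1–C5 bond, the five-membered ring and the C4 stereocentre in one strain-releasing event.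
3. Forward order: silylated methoxyeugenol → achiral cyclobutanone → (R)-γ-lactone (ring formed) → aldol side chain at C3 → carbinol corrected through the ketone → lactone C=O removed (lactol, then silane) → desilylation.
4. Stereochemistry: C4 by catalyst control in the desymmetrising Baeyer–Villiger step; C3 relayed from C4 (aldol anti to the benzyl group, trans); the carbinol centre relayed from C3 by zinc-chelate-controlled hydride delivery.

Key step: step 4

Assumption: both antipodes of the chiral N,N′-dioxide ligand are available, and the one that gives the (R)-lactone on this substrate is used (sense of induction to be confirmed by correlation of lactone 6).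

Abbreviation: Ar = 4-(tert-butyldimethylsilyloxy)-3,5-dimethoxyphenyl; TBS = tert-butyldimethylsilyl.

**Step 1**
Reactants: 1 4-allyl-2,6-dimethoxyphenol (methoxyeugenol)
Product: 2 (4-allyl-2,6-dimethoxyphenoxy)(tert-butyl)dimethylsilane
Conditions: TBSCl, imidazole, DMF, rt
Reagents that add atoms: tert-butyldimethylsilyl chloride, CC(C)(C)[Si](C)(C)Cl
Why: Imidazole-promoted O-silylation of the phenol (silyl ether formation) masks the acylable and oxidisable phenol for the ketene and peracid steps; no stereocentre is involved.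

**Step 2**
Reactants: 2 (4-allyl-2,6-dimethoxyphenoxy)(tert-butyl)dimethylsilane
Product: 3 rac-2,2-dichloro-3-(ArCH2)cyclobutan-1-one
Conditions: Cl3CCOCl, Zn–Cu, POCl3, Et2O, reflux
Reagents that add atoms: trichloroacetyl chloride, ClC(=O)C(Cl)(Cl)Cl
Why: Thermal [2+2] ketene–alkene cycloaddition of dichloroketene, generated in the flask by zinc dechlorination of the acid chloride, places the carbonyl carbon on the terminal CH2 of the alkene; the centre formed is racemic and stops being a stereocentre after step 3.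

**Step 3**
Reactants: 3 rac-2,2-dichloro-3-(ArCH2)cyclobutan-1-one
Product: 4 3-(ArCH2)cyclobutan-1-one (achiral, σ-symmetric)
Conditions: Zn dust, AcOH, rt
Reagents that add atoms: none
Why: Zinc-mediated reductive dehalogenation of an α,α-dichloroketone should give the symmetric cyclobutanone, in which the benzyl-bearing carbon is prochiral.

**Step 4**
Reactants: 4 3-(ArCH2)cyclobutan-1-one
Product: 6 (R)-4-(ArCH2)dihydrofuran-2(3H)-one, via Criegee adduct 5 (not isolated)
Conditions: Sc(OTf)3 (5 mol %), chiral N,N′-dioxide ligand (6 mol %), mCPBA (1.1 equiv), EtOAc, −20 °C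
Reagents that add atoms: 3-chloroperoxybenzoic acid (mCPBA), OOC(=O)c1cccc(Cl)c1
Why: The Sc(III)–N,N′-dioxide complex binds the ketone, the peracid adds to give Criegee adduct 5, and one of the two enantiotopic α-CH2 groups (the one antiperiplanar to the O–O bond in the chiral pocket) shifts from carbon to oxygen with loss of 3-chlorobenzoate, which creates the O1–C5 bond. The closest known reaction type is the catalytic asymmetric Baeyer–Villiger desymmetrisation of prochiral 3-substituted cyclobutanones. The γ-lactone ring is closed by ring expansion (a four- to five-membered 1,2-shift, not an exo or endo cyclisation) and is driven by release of the cyclobutane strain. The only new stereocentre, C4 (R), is set by the catalyst through its choice between the two enantiotopic migrating methylenes, the substrate having no other stereocentre. There is no regiochemical issue because both migrating carbons are equivalent CH2 groups, so the step needs only enantiotopic-group selectivity and chemoselectivity for the strained ketone over the electron-rich arene, which the catalyst, the low temperature and the silylated phenol should secure.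

**Step 5**
Reactants: 7 4-hydroxy-3,5-dimethoxybenzaldehyde (syringaldehyde)
Product: 8 4-(tert-butyldimethylsilyloxy)-3,5-dimethoxybenzaldehyde
Conditions: TBSCl, imidazole, DMF, rt
Reagents that add atoms: tert-butyldimethylsilyl chloride, CC(C)(C)[Si](C)(C)Cl
Why: O-Silylation of the phenol (silyl ether formation) removes the acidic proton so that the aldehyde tolerates the lithium enolate.

**Step 6**
Reactants: 6 (R)-4-(ArCH2)dihydrofuran-2(3H)-one; 8 4-(tert-butyldimethylsilyloxy)-3,5-dimethoxybenzaldehyde
Product: 10 (3S,4R)-3-[hydroxy(Ar)methyl]-4-(ArCH2)dihydrofuran-2(3H)-one (both carbinol epimers), via lithium enolate 9 (not isolated)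
Conditions: LDA, THF, −78 °C; then 8, −78 °C; AcOH quench at −78 °C
Reagents that add atoms: none
Why: Kinetic deprotonation gives lithium enolate 9, whose aldol addition should occur on the ring face anti to the C4 arylmethyl group and so fix the 3,4-trans relationship (C3 S) by substrate control; the carbinol centre is left uncontrolled because steps 7 and 8 correct it.

**Step 7**
Reactants: 10 (3S,4R)-3-[hydroxy(Ar)methyl]-4-(ArCH2)dihydrofuran-2(3H)-one (both carbinol epimers)
Product: 11 (3S,4R)-3-(ArCO)-4-(ArCH2)dihydrofuran-2(3H)-one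
Conditions: Dess–Martin periodinane, CH2Cl2, 0 °C to rt
Reagents that add atoms: none
Why: Dess–Martin oxidation should converge both carbinol epimers on one β-keto lactone, the epimerisable C3 remaining in the favoured trans arrangement.

**Step 8**
Reactants: 11 (3S,4R)-3-(ArCO)-4-(ArCH2)dihydrofuran-2(3H)-one
Product: 12 (3S,4R)-3-[(S)-hydroxy(Ar)methyl]-4-(ArCH2)dihydrofuran-2(3H)-one
Conditions: Zn(BH4)2, Et2O/CH2Cl2, −78 to −20 °C
Reagents that add atoms: none
Why: Chelation-controlled (Cram-chelate) reduction of an α-substituted β-keto ester: zinc bridges the ketone and lactone carbonyl oxygens and hydride should attack the ketone face on the side of H-3, away from C4, giving the syn (S) carbinol.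

**Step 9**
Reactants: 12 (3S,4R)-3-[(S)-hydroxy(Ar)methyl]-4-(ArCH2)dihydrofuran-2(3H)-one
Product: 13 (3S,4R)-3-[(S)-(tert-butyldimethylsilyloxy)(Ar)methyl]-4-(ArCH2)dihydrofuran-2(3H)-one
Conditions: TBSOTf, 2,6-lutidine, CH2Cl2, −78 to 0 °C
Reagents that add atoms: tert-butyldimethylsilyl triflate, CC(C)(C)[Si](C)(C)OS(=O)(=O)C(F)(F)F
Why: Silyl triflate/lutidine O-silylation of the secondary benzylic alcohol runs under non-basic conditions (no retro-aldol) and shields this oxygen from ionisation in step 11.

**Step 10**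
Reactants: 13 (3S,4R)-3-[(S)-(tert-butyldimethylsilyloxy)(Ar)methyl]-4-(ArCH2)dihydrofuran-2(3H)-one
Product: 14 (3S,4R)-3-[(S)-(tert-butyldimethylsilyloxy)(Ar)methyl]-4-(ArCH2)tetrahydrofuran-2-ol (both anomers)
Conditions: DIBAL-H (1.2 equiv), CH2Cl2, −78 °C; Rochelle salt work-up
Reagents that add atoms: none
Why: Partial reduction of a lactone to the lactol by DIBAL-H should stop at the stable aluminium hemiacetal at −78 °C, with the silyl ethers inert.

**Step 11**
Reactants: 14 (3S,4R)-3-[(S)-(tert-butyldimethylsilyloxy)(Ar)methyl]-4-(ArCH2)tetrahydrofuran-2-ol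
Product: 16 (3R,4R)-3-[(S)-(tert-butyldimethylsilyloxy)(Ar)methyl]-4-(ArCH2)tetrahydrofuran, via oxocarbenium ion 15 (not isolated)
Conditions: Et3SiH (5 equiv), BF3·OEt2, CH2Cl2, −78 °C; cold NaHCO3 quench
Reagents that add atoms: none
Why: Lewis-acid ionisation of the anomeric hydroxyl gives oxocarbenium ion 15, which the silane should trap by hydride transfer (ionic hydrogenation of a lactol), removing the temporary C2 oxygen without touching the O1–C5 bond or the stereocentres.

**Step 12**
Reactants: 16 (3R,4R)-3-[(S)-(tert-butyldimethylsilyloxy)(Ar)methyl]-4-(ArCH2)tetrahydrofuran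
Product: 17 (S)-[(3R,4R)-4-(4-hydroxy-3,5-dimethoxybenzyl)tetrahydrofuran-3-yl](4-hydroxy-3,5-dimethoxyphenyl)methanol (target)
Conditions: TBAF (4 equiv), AcOH (4 equiv), THF, 0 °C to rt
Reagents that add atoms: none
Why: Fluoride should cleave all three Si–O bonds (two aryl and one secondary alkyl silyl ether), the acetic acid buffer keeping the phenols protonated so that quinone methide formation and phenoxide oxidation are suppressed.

**Compound list**

1 | 4-allyl-2,6-dimethoxyphenol (methoxyeugenol) | C=CCc1cc(OC)c(O)c(OC)c1 | starting material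
2 | (4-allyl-2,6-dimethoxyphenoxy)(tert-butyl)dimethylsilane | C=CCc1cc(OC)c(O[Si](C)(C)C(C)(C)C)c(OC)c1 | intermediate
3 | rac-2,2-dichloro-3-[4-(tert-butyldimethylsilyloxy)-3,5-dimethoxybenzyl]cyclobutan-1-one | O=C1CC(Cc2cc(OC)c(O[Si](C)(C)C(C)(C)C)c(OC)c2)C1(Cl)Cl | intermediate
4 | 3-[4-(tert-butyldimethylsilyloxy)-3,5-dimethoxybenzyl]cyclobutan-1-one | O=C1CC(Cc2cc(OC)c(O[Si](C)(C)C(C)(C)C)c(OC)c2)C1 | intermediate
5 | Criegee adduct: 1-hydroxy-3-[4-(tert-butyldimethylsilyloxy)-3,5-dimethoxybenzyl]cyclobutyl 3-chloroperoxybenzoate | OC1(OOC(=O)c2cccc(Cl)c2)CC(Cc2cc(OC)c(O[Si](C)(C)C(C)(C)C)c(OC)c2)C1 | intermediate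
6 | (R)-4-[4-(tert-butyldimethylsilyloxy)-3,5-dimethoxybenzyl]dihydrofuran-2(3H)-one | O=C1C[C@@H](Cc2cc(OC)c(O[Si](C)(C)C(C)(C)C)c(OC)c2)CO1 | intermediate
7 | 4-hydroxy-3,5-dimethoxybenzaldehyde (syringaldehyde) | O=Cc1cc(OC)c(O)c(OC)c1 | starting material
8 | 4-(tert-butyldimethylsilyloxy)-3,5-dimethoxybenzaldehyde | O=Cc1cc(OC)c(O[Si](C)(C)C(C)(C)C)c(OC)c1 | intermediate
9 | lithium enolate of 6 | [Li]OC1=C[C@@H](Cc2cc(OC)c(O[Si](C)(C)C(C)(C)C)c(OC)c2)CO1 | intermediate
10 | (3S,4R)-3-{hydroxy[4-(tert-butyldimethylsilyloxy)-3,5-dimethoxyphenyl]methyl}-4-[4-(tert-butyldimethylsilyloxy)-3,5-dimethoxybenzyl]dihydrofuran-2(3H)-one, both carbinol epimers | COc1cc(C[C@H]2COC(=O)[C@@H]2C(O)c2cc(OC)c(O[Si](C)(C)C(C)(C)C)c(OC)c2)cc(OC)c1O[Si](C)(C)C(C)(C)C | intermediate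
11 | (3S,4R)-3-[4-(tert-butyldimethylsilyloxy)-3,5-dimethoxybenzoyl]-4-[4-(tert-butyldimethylsilyloxy)-3,5-dimethoxybenzyl]dihydrofuran-2(3H)-one | COc1cc(C[C@H]2COC(=O)[C@@H]2C(=O)c2cc(OC)c(O[Si](C)(C)C(C)(C)C)c(OC)c2)cc(OC)c1O[Si](C)(C)C(C)(C)C | intermediate
12 | (3S,4R)-3-{(S)-hydroxy[4-(tert-butyldimethylsilyloxy)-3,5-dimethoxyphenyl]methyl}-4-[4-(tert-butyldimethylsilyloxy)-3,5-dimethoxybenzyl]dihydrofuran-2(3H)-one | COc1cc(C[C@H]2COC(=O)[C@@H]2[C@H](O)c2cc(OC)c(O[Si](C)(C)C(C)(C)C)c(OC)c2)cc(OC)c1O[Si](C)(C)C(C)(C)C | intermediate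
13 | (3S,4R)-3-{(S)-(tert-butyldimethylsilyloxy)[4-(tert-butyldimethylsilyloxy)-3,5-dimethoxyphenyl]methyl}-4-[4-(tert-butyldimethylsilyloxy)-3,5-dimethoxybenzyl]dihydrofuran-2(3H)-one | COc1cc(C[C@H]2COC(=O)[C@@H]2[C@H](O[Si](C)(C)C(C)(C)C)c2cc(OC)c(O[Si](C)(C)C(C)(C)C)c(OC)c2)cc(OC)c1O[Si](C)(C)C(C)(C)C | intermediate
14 | (3S,4R)-3-{(S)-(tert-butyldimethylsilyloxy)[4-(tert-butyldimethylsilyloxy)-3,5-dimethoxyphenyl]methyl}-4-[4-(tert-butyldimethylsilyloxy)-3,5-dimethoxybenzyl]tetrahydrofuran-2-ol, both anomers | COc1cc(C[C@H]2COC(O)[C@@H]2[C@H](O[Si](C)(C)C(C)(C)C)c2cc(OC)c(O[Si](C)(C)C(C)(C)C)c(OC)c2)cc(OC)c1O[Si](C)(C)C(C)(C)C | intermediate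
15 | cyclic oxocarbenium ion from 14 (C2=O1+) | COc1cc(C[C@H]2C[O+]=C[C@@H]2[C@H](O[Si](C)(C)C(C)(C)C)c2cc(OC)c(O[Si](C)(C)C(C)(C)C)c(OC)c2)cc(OC)c1O[Si](C)(C)C(C)(C)C | intermediate
16 | (3R,4R)-3-{(S)-(tert-butyldimethylsilyloxy)[4-(tert-butyldimethylsilyloxy)-3,5-dimethoxyphenyl]methyl}-4-[4-(tert-butyldimethylsilyloxy)-3,5-dimethoxybenzyl]tetrahydrofuran | COc1cc(C[C@H]2COC[C@@H]2[C@H](O[Si](C)(C)C(C)(C)C)c2cc(OC)c(O[Si](C)(C)C(C)(C)C)c(OC)c2)cc(OC)c1O[Si](C)(C)C(C)(C)C | intermediate
17 | (S)-[(3R,4R)-4-(4-hydroxy-3,5-dimethoxybenzyl)tetrahydrofuran-3-yl](4-hydroxy-3,5-dimethoxyphenyl)methanol | COc1cc(C[C@H]2COC[C@@H]2[C@H](O)c2cc(OC)c(O)c(OC)c2)cc(OC)c1O | target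

**Step count and risks**

Total step count: 12. Longest linear sequence: 11 steps (steps 1–4 and 6–12 from methoxyeugenol); step 5 is a one-step side branch.

Steps most likely to fail:

1. Step 4. The risk is erosion of enantiotopic-group selectivity, because uncatalysed peracid oxidation of the strained ketone can compete with the catalysed pathway, or an unexpected sense of induction. The fallback replaces catalysis by a classical resolution, setting out from 4 and returning at 6. Cyclobutanone 4 is oxidised with mCPBA/NaHCO3 in CH2Cl2 to the racemic lactone F1. F1 is opened with (R)-1-phenylethylamine (AlMe3, CH2Cl2) to two diastereomeric γ-hydroxy amides, which are separated by crystallisation or chromatography. The (3R)-configured hydroxy amide F2 is relactonised with TsOH in toluene at 80 °C, which should return lactone 6 and release the amine.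

2. Step 11. The risks are competing ionisation at the electron-rich benzylic silyl ether, capture of the oxocarbenium ion by one of the electron-rich arenes, and epimerisation at C3 through the enol ether. The fallback avoids any cation, setting out from 13 and returning at 16. Lactone 13 is reduced with LiBH4 (THF, 0 °C to rt) to the 1,4-diol F3. F3 is closed to the oxolane by Mitsunobu cyclodehydration (PPh3, DIAD, THF, 0 °C), the silylated secondary oxygen being unable to take part.

3. Step 8. The risk is insufficient facial selectivity in hydride delivery if the open, non-chelated transition state competes with the zinc chelate. The fallback changes from substrate control to catalyst control, setting out from 11 and returning at 12. Ketone 11 is reduced with BH3·SMe2 and the (R)-configured methyl oxazaborolidine (CBS reduction, THF, −20 °C), which on the aryl-as-large-group model should deliver the S carbinol. This makes no new compound (F0).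

**Further compounds**

F1 | step 4 | rac-4-[4-(tert-butyldimethylsilyloxy)-3,5-dimethoxybenzyl]dihydrofuran-2(3H)-one | O=C1CC(Cc2cc(OC)c(O[Si](C)(C)C(C)(C)C)c(OC)c2)CO1
F2 | step 4 | (R)-4-[4-(tert-butyldimethylsilyloxy)-3,5-dimethoxyphenyl]-3-(hydroxymethyl)-N-[(R)-1-phenylethyl]butanamide | O=C(N[C@H](C)c1ccccc1)C[C@@H](Cc2cc(OC)c(O[Si](C)(C)C(C)(C)C)c(OC)c2)CO
F3 | step 11 | (2R,3R)-2-{(S)-(tert-butyldimethylsilyloxy)[4-(tert-butyldimethylsilyloxy)-3,5-dimethoxyphenyl]methyl}-3-[4-(tert-butyldimethylsilyloxy)-3,5-dimethoxybenzyl]butane-1,4-diol | COc1cc(C[C@@H](CO)[C@H](CO)[C@H](O[Si](C)(C)C(C)(C)C)c2cc(OC)c(O[Si](C)(C)C(C)(C)C)c(OC)c2)cc(OC)c1O[Si](C)(C)C(C)(C)C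
F0 | step 8 | none | none
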